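Ring C is disconnected at C3–C4. The aryl ketone carbon C4, the methylene C3 and the oxygen-bearing benzylic stereocentre C2 with its hydrogen are exactly what arises when the formyl C–H bond of ring A adds across an aryl 1-arylvinyl ether, O1–C2(=C3H2)–ring B. A single enantioselective rhodium-catalysed intramolecular hydroacylation therefore closes ring C, makes C3–C4 and sets C2. Its substrate is a hexasubstituted benzaldehyde carrying two prenyl groups, silyl ethers on the oxygens that become 5-OH and 7-OH, and a 1-(4-silyloxyphenyl)vinyl group on the third oxygen; that enol ether comes from methylenation of an aryl ester while the formyl carbon is parked as a silylated benzylic alcohol.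

Key step: step 9

Remark (stereochemistry): which hand of the bisphosphine gives the 2S ketone cannot be derived for this new substrate class; the one that does so is to be used.

Remark (design): an aldehyde ortho to an aryl 1-arylvinyl ether is a latent flavylium ion, and an acetal hydrolysed beside the enol ether would pass through an oxocarbenium ion that the enol ether can trap. The formyl carbon is therefore carried through the methylenation as a silylated benzylic alcohol and released by base and MnO2. From the enol ether onward all material is kept free of acid (Et3N-deactivated silica).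

Step 1
Reactants: 1 2,4,6-trihydroxybenzaldehyde; 2 prenyl bromide (1-bromo-3-methylbut-2-ene)
Product: 3 2,4,6-trihydroxy-3,5-bis(3-methylbut-2-enyl)benzaldehyde
Conditions: 2 (2.1 equiv), KOH (10% aq.), 0 °C to rt
Reagents that add atoms: none
Why: C-alkylation of a phloroglucinol-type phenoxide (ambident phenolate alkylation), which in water is hydrogen-bonded at oxygen and should react through its two equivalent free ring carbons, the diprenyl compound being separated from mono- and over-alkylated material.

Step 2
Reactants: 3 2,4,6-trihydroxy-3,5-bis(3-methylbut-2-enyl)benzaldehyde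
Product: 4 2,4-bis(tert-butyldimethylsilyloxy)-6-hydroxy-3,5-bis(3-methylbut-2-enyl)benzaldehyde
Conditions: TBSCl (2.2 equiv), imidazole, DMF, 0 °C to rt
Reagents that add atoms: tert-butyldimethylsilyl chloride, CC(C)(C)[Si](C)(C)Cl
Why: Silyl ether formation should stop after the 4-hydroxyl and one of the two equivalent ortho hydroxyls, because the remaining hydroxyl is locked in a hydrogen bond to the formyl oxygen and is the least nucleophilic, which is the usual chelation-based differentiation of 2,4,6-trihydroxyaryl carbonyl compounds.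

Step 3
Reactants: 5 4-hydroxybenzoic acid
Product: 7 4-(triisopropylsilyloxy)benzoic acid, via triisopropylsilyl ester 6 (not isolated)
Conditions: TIPSCl (2.2 equiv), imidazole, DMF, rt; then K2CO3 (1 equiv), THF/H2O, rt; citric acid work-up
Reagents that add atoms: triisopropylsilyl chloride, CC(C)[Si](Cl)(C(C)C)C(C)C
Why: Exhaustive silylation gives the silyl ester silyl ether, and selective hydrolysis then removes only the silyl ester, by far the more labile Si–O bond, under mild base that leaves the aryl triisopropylsilyl ether intact.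

Step 4
Reactants: 7 4-(triisopropylsilyloxy)benzoic acid; 4 2,4-bis(tert-butyldimethylsilyloxy)-6-hydroxy-3,5-bis(3-methylbut-2-enyl)benzaldehyde
Product: 9 3,5-bis(tert-butyldimethylsilyloxy)-2-formyl-4,6-bis(3-methylbut-2-enyl)phenyl 4-(triisopropylsilyloxy)benzoate, via acid chloride 8 (not isolated)
Conditions: 7, (COCl)2, DMF (cat.), CH2Cl2, 0 °C to rt, evaporation; then 4, Et3N, DMAP (cat.), CH2Cl2, 0 °C to rt
Reagents that add atoms: none
Why: Acid chloride formation through the Vilsmeier-type chloroiminium species is followed by DMAP-catalysed acylation (nucleophilic catalysis) of the only free phenol, the acylpyridinium ion being reactive enough to overcome the hydrogen bond and the two ortho substituents.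

Step 5
Reactants: 9 3,5-bis(tert-butyldimethylsilyloxy)-2-formyl-4,6-bis(3-methylbut-2-enyl)phenyl 4-(triisopropylsilyloxy)benzoate
Product: 10 3,5-bis(tert-butyldimethylsilyloxy)-2-[(dimethylphenylsilyloxy)methyl]-4,6-bis(3-methylbut-2-enyl)phenyl 4-(triisopropylsilyloxy)benzoate
Conditions: PhMe2SiH (1.5 equiv), RhCl(PPh3)3 (2 mol%), toluene, 50 °C
Reagents that add atoms: dimethylphenylsilane, C[SiH](C)c1ccccc1
Why: Rhodium-catalysed carbonyl hydrosilylation reduces and silylates the formyl group in one neutral operation, so that no free alkoxide ever sits next to the aryl ester or the aryl silyl ether (no acyl or silyl migration), while esters and trisubstituted alkenes are not hydrosilylated under these conditions.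

Step 6
Reactants: 10 3,5-bis(tert-butyldimethylsilyloxy)-2-[(dimethylphenylsilyloxy)methyl]-4,6-bis(3-methylbut-2-enyl)phenyl 4-(triisopropylsilyloxy)benzoate
Product: 11 1,5-bis(tert-butyldimethylsilyloxy)-2-[(dimethylphenylsilyloxy)methyl]-4,6-bis(3-methylbut-2-enyl)-3-[1-(4-triisopropylsilyloxyphenyl)vinyloxy]benzene
Conditions: Cp2TiMe2 (3 equiv), toluene/THF, 70 °C, dark; filtration through basic alumina
Reagents that add atoms: dimethyltitanocene Cp2TiMe2, C[Ti](C)(C1C=CC=C1)C1C=CC=C1
Why: Petasis methylenation, in which Cp2Ti=CH2 formed thermally from Cp2TiMe2 undergoes [2+2] cycloaddition and cycloreversion with the only carbonyl group present, should convert the aryl ester into the aryl 1-arylvinyl ether under non-acidic conditions that tolerate silyl ethers and trisubstituted alkenes.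

Step 7
Reactants: 11 1,5-bis(tert-butyldimethylsilyloxy)-2-[(dimethylphenylsilyloxy)methyl]-4,6-bis(3-methylbut-2-enyl)-3-[1-(4-triisopropylsilyloxyphenyl)vinyloxy]benzene
Product: 12 [2,4-bis(tert-butyldimethylsilyloxy)-3,5-bis(3-methylbut-2-enyl)-6-[1-(4-triisopropylsilyloxyphenyl)vinyloxy]phenyl]methanol
Conditions: K2CO3 (0.1 equiv), MeOH/THF, 0 °C, short reaction time; product used crude
Reagents that add atoms: none
Why: Base-catalysed methanolysis should cleave the alkyl dimethylphenylsilyl ether, the least hindered and most electrophilic silicon in the molecule, far faster than the doubly ortho-substituted aryl TBS ethers or the aryl TIPS ether, and a basic medium cannot protonate the enol ether.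

Step 8
Reactants: 12 [2,4-bis(tert-butyldimethylsilyloxy)-3,5-bis(3-methylbut-2-enyl)-6-[1-(4-triisopropylsilyloxyphenyl)vinyloxy]phenyl]methanol
Product: 13 2,4-bis(tert-butyldimethylsilyloxy)-3,5-bis(3-methylbut-2-enyl)-6-[1-(4-triisopropylsilyloxyphenyl)vinyloxy]benzaldehyde
Conditions: MnO2 (activated, excess), CH2Cl2, rt; Et3N-deactivated silica
Reagents that add atoms: none
Why: MnO2 oxidation of an electron-rich benzylic alcohol is a neutral heterogeneous process that stops at the aldehyde and keeps acid away from the aldehyde–enol ether pair, which acid would cyclise to a flavylium ion.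

Step 9
Reactants: 13 2,4-bis(tert-butyldimethylsilyloxy)-3,5-bis(3-methylbut-2-enyl)-6-[1-(4-triisopropylsilyloxyphenyl)vinyloxy]benzaldehyde
Product: 14 (2S)-5,7-bis(tert-butyldimethylsilyloxy)-6,8-bis(3-methylbut-2-enyl)-2-(4-triisopropylsilyloxyphenyl)chroman-4-one
Conditions: [Rh(nbd)2]BF4 (5 mol%), DTBM-SEGPHOS (5.5 mol%, antipode giving 2S), H2 then Ar (activation before 13 is added), 2,6-di-tert-butyl-4-methylpyridine (10 mol%), ClCH2CH2Cl, 40 °C
Reagents that add atoms: none
Why: Proposed new method: the cationic bisphosphine complex of monovalent rhodium adds oxidatively into the formyl C–H bond to give an acyl rhodium hydride (trivalent rhodium) with the enol ether bound; migratory insertion then transfers the hydride to the aryl-substituted alkene carbon C2 and leaves rhodium on C3, after which the seven-membered rhodacycle (acyl and alkyl ligands) collapses by C–C reductive elimination to the C3–C4 bond. The closest known reaction type is the enantioselective rhodium-catalysed cyclisation of aldehydes onto tethered 1,1-disubstituted alkenes, as in 4-substituted pent-4-enals (3-substituted cyclopentanones) and 2-(2-substituted allyl)benzaldehydes (3-substituted tetralones); an aryl 1-arylvinyl ether as the alkene and a chroman-4-one as the product have not been shown. Ring C closes in the 6-endo-trig mode, the acyl carbon bonding to the terminal alkene carbon with both alkene carbons inside the new ring. The only new stereocentre, C2, is created when the hydride is delivered to one face of the alkene, and that face is chosen by the C2-symmetric chiral bisphosphine on rhodium (catalyst control, since the substrate has no stereocentre). The step needs 6-endo over 5-exo regioselectivity and insertion faster than decarbonylation: the 5-exo path would place rhodium on a fully substituted oxygen-bearing benzylic carbon and end in a quaternary benzofuran-3-one centre, O1 and the flanking prenyl group hold the alkene beside the acyl metal, both prenyl alkenes stand meta to the formyl group and cannot reach it, and the enol ether has no allylic hydrogen and so cannot isomerise. The silyl ether on the other ortho oxygen prevents a phenoxide chelate that would hold rhodium away from the alkene, and the hindered pyridine traps adventitious acid that would otherwise drive flavylium formation.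

Step 10
Reactants: 14 (2S)-5,7-bis(tert-butyldimethylsilyloxy)-6,8-bis(3-methylbut-2-enyl)-2-(4-triisopropylsilyloxyphenyl)chroman-4-one
Product: 15 (2S)-5,7-dihydroxy-2-(4-hydroxyphenyl)-6,8-bis(3-methylbut-2-enyl)chroman-4-one (6,8-diprenylnaringenin)
Conditions: Bu4NF (4 equiv), AcOH (5 equiv), THF, 0 °C to rt
Reagents that add atoms: none
Why: Fluoride-mediated cleavage of the three aryl silyl ethers is buffered with acetic acid so that no free phenoxide opens ring C by retro-oxa-Michael reaction to the chalcone, which should preserve the C2 configuration and leave the prenyl groups untouched.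

Compound list
1 | 2,4,6-trihydroxybenzaldehyde | O=Cc1c(O)cc(O)cc1O | starting material
2 | prenyl bromide (1-bromo-3-methylbut-2-ene) | CC(C)=CCBr | starting material
3 | 2,4,6-trihydroxy-3,5-bis(3-methylbut-2-enyl)benzaldehyde | O=Cc1c(O)c(CC=C(C)C)c(O)c(CC=C(C)C)c1O | intermediate
4 | 2,4-bis(tert-butyldimethylsilyloxy)-6-hydroxy-3,5-bis(3-methylbut-2-enyl)benzaldehyde | O=Cc1c(O)c(CC=C(C)C)c(O[Si](C)(C)C(C)(C)C)c(CC=C(C)C)c1O[Si](C)(C)C(C)(C)C | intermediate
5 | 4-hydroxybenzoic acid | OC(=O)c1ccc(O)cc1 | starting material
6 | triisopropylsilyl 4-(triisopropylsilyloxy)benzoate (not isolated) | CC(C)[Si](OC(=O)c1ccc(O[Si](C(C)C)(C(C)C)C(C)C)cc1)(C(C)C)C(C)C | intermediate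
7 | 4-(triisopropylsilyloxy)benzoic acid | OC(=O)c1ccc(O[Si](C(C)C)(C(C)C)C(C)C)cc1 | intermediate
8 | 4-(triisopropylsilyloxy)benzoyl chloride (not isolated) | ClC(=O)c1ccc(O[Si](C(C)C)(C(C)C)C(C)C)cc1 | intermediate
9 | 3,5-bis(tert-butyldimethylsilyloxy)-2-formyl-4,6-bis(3-methylbut-2-enyl)phenyl 4-(triisopropylsilyloxy)benzoate | O=Cc1c(OC(=O)c2ccc(O[Si](C(C)C)(C(C)C)C(C)C)cc2)c(CC=C(C)C)c(O[Si](C)(C)C(C)(C)C)c(CC=C(C)C)c1O[Si](C)(C)C(C)(C)C | intermediate
10 | 3,5-bis(tert-butyldimethylsilyloxy)-2-[(dimethylphenylsilyloxy)methyl]-4,6-bis(3-methylbut-2-enyl)phenyl 4-(triisopropylsilyloxy)benzoate | C[Si](C)(OCc1c(OC(=O)c2ccc(O[Si](C(C)C)(C(C)C)C(C)C)cc2)c(CC=C(C)C)c(O[Si](C)(C)C(C)(C)C)c(CC=C(C)C)c1O[Si](C)(C)C(C)(C)C)c1ccccc1 | intermediate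
11 | 1,5-bis(tert-butyldimethylsilyloxy)-2-[(dimethylphenylsilyloxy)methyl]-4,6-bis(3-methylbut-2-enyl)-3-[1-(4-triisopropylsilyloxyphenyl)vinyloxy]benzene | C[Si](C)(OCc1c(OC(=C)c2ccc(O[Si](C(C)C)(C(C)C)C(C)C)cc2)c(CC=C(C)C)c(O[Si](C)(C)C(C)(C)C)c(CC=C(C)C)c1O[Si](C)(C)C(C)(C)C)c1ccccc1 | intermediate
12 | [2,4-bis(tert-butyldimethylsilyloxy)-3,5-bis(3-methylbut-2-enyl)-6-[1-(4-triisopropylsilyloxyphenyl)vinyloxy]phenyl]methanol | OCc1c(OC(=C)c2ccc(O[Si](C(C)C)(C(C)C)C(C)C)cc2)c(CC=C(C)C)c(O[Si](C)(C)C(C)(C)C)c(CC=C(C)C)c1O[Si](C)(C)C(C)(C)C | intermediate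
13 | 2,4-bis(tert-butyldimethylsilyloxy)-3,5-bis(3-methylbut-2-enyl)-6-[1-(4-triisopropylsilyloxyphenyl)vinyloxy]benzaldehyde | C=C(Oc1c(CC=C(C)C)c(O[Si](C)(C)C(C)(C)C)c(CC=C(C)C)c(O[Si](C)(C)C(C)(C)C)c1C=O)c1ccc(O[Si](C(C)C)(C(C)C)C(C)C)cc1 | intermediate
14 | (2S)-5,7-bis(tert-butyldimethylsilyloxy)-6,8-bis(3-methylbut-2-enyl)-2-(4-triisopropylsilyloxyphenyl)chroman-4-one | CC(C)=CCc1c(O[Si](C)(C)C(C)(C)C)c(CC=C(C)C)c2c(c1O[Si](C)(C)C(C)(C)C)C(=O)C[C@@H](c1ccc(O[Si](C(C)C)(C(C)C)C(C)C)cc1)O2 | intermediate
15 | (2S)-5,7-dihydroxy-2-(4-hydroxyphenyl)-6,8-bis(3-methylbut-2-enyl)chroman-4-one (6,8-diprenylnaringenin) | CC(C)=CCc1c(O)c(CC=C(C)C)c2c(c1O)C(=O)C[C@@H](c1ccc(O)cc1)O2 | target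

Total step count: 10. Longest linear sequence: 9 steps (1 → 3 → 4 → 9 → 10 → 11 → 12 → 13 → 14 → 15, steps 1, 2 and 4 to 10); step 3 is a one-step side branch.

Steps most likely to fail

Step 9 (proposed new method). The processes that may defeat it are:
- slow insertion into the doubly ortho-substituted formyl group, followed by decarbonylation of the acyl rhodium hydride;
- 5-exo closure to the benzofuranone;
- poor facial selectivity in hydride delivery;
- acid-triggered cyclisation of the aldehyde–enol ether pair.

The fallback uses known chemistry, the enantioselective conjugate addition of an arylboronic acid to a chromone. It sets out from prenyl bromide 2 and returns to the route at 14. Commercial 2,4,6-trihydroxyacetophenone is C-diprenylated with 2 (KOH, water) to 1-[2,4,6-trihydroxy-3,5-bis(3-methylbut-2-enyl)phenyl]ethanone F1. Silylation of the two non-chelated hydroxyls (TBSCl, imidazole) gives 1-[2,4-bis(tert-butyldimethylsilyloxy)-6-hydroxy-3,5-bis(3-methylbut-2-enyl)phenyl]ethanone F2. Condensation with N,N-dimethylformamide dimethyl acetal gives (E)-1-[2,4-bis(tert-butyldimethylsilyloxy)-6-hydroxy-3,5-bis(3-methylbut-2-enyl)phenyl]-3-(dimethylamino)prop-2-en-1-one F3. Cyclisation with loss of dimethylamine (pyridinium p-toluenesulfonate, toluene, 80 °C) gives 5,7-bis(tert-butyldimethylsilyloxy)-6,8-bis(3-methylbut-2-enyl)chromen-4-one F4. Asymmetric 1,4-addition of commercial 4-(triisopropylsilyloxy)phenylboronic acid (Pd(OCOCF3)2, the t-BuPyOx enantiomer that gives 2S flavanones, NH4PF6, H2O, ClCH2CH2Cl, 60 °C) should then give 14, which is deprotected as in step 10.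

Step 1. The processes that may defeat it are a second alkylation at an already prenylated carbon with loss of aromaticity, O-alkylation, and incomplete second alkylation, all of which lower the amount of 3 that can be separated. The fallback sets out from 1 and returns at 3. It replaces phenoxide alkylation by Friedel–Crafts prenylation of the neutral phenol with 2-methylbut-3-en-2-ol and BF3·OEt2 in dioxane at rt, an electrophilic substitution that cannot dearomatise the ring or alkylate oxygen; it is stopped before chroman formation sets in. No new compound is made (F0).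

Step 7. The processes that may defeat it are base-induced transfer of the neighbouring aryl silyl group to the freed benzylic oxygen and partial loss of an aryl silyl ether. The fallback sets out from 11 and returns at 13, bypassing 12. It is a direct oxidative desilylation under Swern conditions ((COCl)2, DMSO, CH2Cl2, −78 to −40 °C, then Et3N), which converts primary trimethylsilyl-type ethers straight into aldehydes without a free alkoxide and leaves bulkier and aryl silyl ethers alone. No new compound is made (F0).

Further compounds
F1 | step 9 | 1-[2,4,6-trihydroxy-3,5-bis(3-methylbut-2-enyl)phenyl]ethanone | CC(=O)c1c(O)c(CC=C(C)C)c(O)c(CC=C(C)C)c1O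
F2 | step 9 | 1-[2,4-bis(tert-butyldimethylsilyloxy)-6-hydroxy-3,5-bis(3-methylbut-2-enyl)phenyl]ethanone | CC(=O)c1c(O)c(CC=C(C)C)c(O[Si](C)(C)C(C)(C)C)c(CC=C(C)C)c1O[Si](C)(C)C(C)(C)C
F3 | step 9 | (E)-1-[2,4-bis(tert-butyldimethylsilyloxy)-6-hydroxy-3,5-bis(3-methylbut-2-enyl)phenyl]-3-(dimethylamino)prop-2-en-1-one | CN(C)/C=C/C(=O)c1c(O)c(CC=C(C)C)c(O[Si](C)(C)C(C)(C)C)c(CC=C(C)C)c1O[Si](C)(C)C(C)(C)C
F4 | step 9 | 5,7-bis(tert-butyldimethylsilyloxy)-6,8-bis(3-methylbut-2-enyl)chromen-4-one | CC(C)=CCc1c(O[Si](C)(C)C(C)(C)C)c(CC=C(C)C)c2occc(=O)c2c1O[Si](C)(C)C(C)(C)C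
F0 | step 1 | none | none
F0 | step 7 | none | none
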